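## The problem

The target is a C2-symmetric 3,4-disubstituted oxolane whose only stereochemical content is the trans (3R,4R) relationship of two adjacent ring methines, each carrying a 3,4-dimethoxybenzyl arm. Nothing on the ring or the arms remains to direct chemistry, so both stereocentres and both aryl–CH2–C linkages have to be made at a more oxidised stage and then carried through unchanged. Because the two centres are vicinal, one centre fixed in a five-membered ring can set the other by a trans-selective reaction at the neighbouring carbon. The real task is therefore the absolute configuration of the first centre. The veratryl rings are electron-rich: strong oxidants, ether-cleaving Lewis acids and any cationic centre that could close onto the arene in Friedel–Crafts fashion must be avoided. The ring oxygen lies between two CH2 groups, which points to a late ether closure from a 1,4-diol and to a γ-butyrolactone as its precursor. At the lactone level, C4 carries a CH2–aryl arm and a CH2–O arm on a four-carbon chain that ends in a carbonyl. That pattern is what remains when an aryl nucleophile opens the cyclopropane CH2 of a 2-oxo-3-oxabicyclo[3.1.0]hexane-1-carboxylate, and this bicycle is available as one enantiomer from epichlorohydrin and a malonate.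

## Retrosynthesis

**Ether closure.** Target 17 is cut at one ring C–O bond to give the C2-symmetric diol 15, with monotosylate 16 as the species that actually closes. The cut is at a CH2 carbon, so neither stereocentre is touched, and the symmetry of 15 makes the choice of hydroxyl irrelevant. Direct deoxygenation of the lactone carbonyl is the neighbouring option and is kept as a fallback. The forward reaction has to achieve mono-activation followed by 5-exo-tet closure.

**Oxidation level.** Diol 15 is traced to the trans lactone 14. No skeletal bond is cut; the carbonyl is reintroduced because it makes C3 enolisable and so allows the second arm to be attached. The forward step is a complete hydride reduction of a lactone.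

**Second arylmethyl arm.** Lactone 14 is cut at the C3–CH2 bond to give the lithium enolate 13 of monosubstituted lactone 11 and the commercial benzylic bromide 12. Cutting the central C3–C4 bond or both aryl–CH2 bonds would set both centres at once but gives up the reliable relay from C4 to C3. The precursor has one stereocentre and one arm. The forward alkylation must be trans-selective and must stop at monoalkylation.

**Return of the ester.** Lactone 11 is traced to the malonate-type lactone ester 10 by adding a methoxycarbonyl group at C3. This is a retrosynthetic complication that pays off in the next cut, because it provides the second acceptor needed to stabilise the enolate released there. The forward step is a dealkoxycarbonylation that must not disturb C4.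

**Key disconnection.** Lactone ester 10 is cut at the aryl–CH2 bond of the C4 arm, and that CH2 is reconnected to C3. This gives the bicyclic cyclopropane lactone 6 and the aryl Grignard reagent 8, with the magnesium enolate 9 as the immediate product of bond formation. Compared with an asymmetric conjugate addition to a butenolide or an auxiliary-controlled alkylation, the stereocentre is already present in 6 and is not involved in the step. The forward reaction must send the aryl group to the cyclopropane CH2 and not to the methine or to either carbonyl.

**Building blocks.** Bicycle 6 is cut at both cyclopropane bonds to the quaternary carbon and at the lactone acyl–oxygen bond, giving dimethyl malonate 1 and (R)-epichlorohydrin 2. The sequence passes through alkoxide 3, epoxide 4 and cyclopropane 5 in one flask. Grignard reagent 8 comes from aryl bromide 7. All four starting materials are inexpensive, and the single stereocentre is bought.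

## Roads not taken

**Alternative 1:** The cut is at both ring C–C bonds next to the oxygen-bearing carbons (C2–C3 and C4–C5). In the forward sense the dilithium bis-enolate of di-(−)-menthyl succinate A1, formed with lithium 2,2,6,6-tetramethylpiperidide, would be alkylated twice by bis(chloromethyl) ether A2 to give di-(−)-menthyl (3R,4R)-tetrahydrofuran-3,4-dicarboxylate A3.
- Merits: the ring and both stereocentres arise in one operation, and the symmetry of the target is used fully.
- Weak points:
  - A3 contains neither aryl ring. Both esters would have to be reduced, activated and joined to aryl nucleophiles at β-branched primary carbons, twice over.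
  - A2 is a potent carcinogen.
  - Menthyl-ester induction in such dianion bis-alkylations rests on simple dihaloalkanes. An α-chloro ether reacts through a much looser, more cationic transition state, so the facial selectivity cannot be assumed.
  - The β-alkoxy ester product can reopen by E1cB elimination under the strongly basic conditions.
- Comparison: on paper this road is level with or about two steps shorter than the chosen plan, and it reaches the heterocycle much earlier. The chosen plan sets against this an absolute configuration taken from a purchased epoxide instead of an untested auxiliary induction, aryl–CH2 bonds that are either bought or made by strain release, and no hazardous bis-electrophile.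

**Alternative 2:** The cut is at both CH2–aryl bonds. The bis-amide (2R,3R)-2,3-dimethyl-N1,N4-di(quinolin-8-yl)butanediamide A5, made from (2R,3R)-2,3-dimethylbutanedioic acid A4, would be arylated at both methyl groups with 4-iodo-1,2-dimethoxybenzene A6 under Pd(OAc)2 catalysis (divalent palladium) with a silver carboxylate. The product would be (2R,3R)-2,3-bis(3,4-dimethoxybenzyl)-N1,N4-di(quinolin-8-yl)succinamide A7.
- Merits: both aryl–CH2 bonds form in one convergent step on a substrate that already has both stereocentres, and A6 is commercial.
- Weak points:
  - Enantiopure A4 is not a commodity and would need a resolution or its own asymmetric synthesis.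
  - Each methine C–H in A5 is β to the far amide, so methine palladation competes with methyl palladation.
  - Arylation of a methyl group is prone to run on to the diaryl stage.
  - The α-stereocentres sit next to amide carbonyls under hot, basic conditions and can epimerise towards the meso series.
  - Two robust secondary amides must then be activated and reduced.
- Comparison: counted from A4 this road could be a step or two shorter than the chosen plan. The chosen plan has no stereocentre exposed to epimerising conditions, no selectivity problem between C–H bonds, and no directing-group removal.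

**Alternative 3:** The cut is at the central C3–C4 bond. Two molecules of the lithium enolate of (4S)-4-benzyl-3-[3-(3,4-dimethoxyphenyl)propanoyl]-1,3-oxazolidin-2-one A8 would be oxidised with PhI(OAc)2 or CuCl2 (divalent copper) and joined α-carbon to α-carbon. The product would be (2R,3R)-2,3-bis(3,4-dimethoxybenzyl)succinyl bis[(S)-4-benzyloxazolidin-2-one] A9, which reductive removal of the auxiliaries would take to diol 15.
- Merits: this is the shortest road, about four steps, and it uses the symmetry completely. Both stereocentres and the central bond form together, and it joins the chosen route at 15.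
- Weak points:
  - The coupling is a radical dimerisation. Its diastereoselectivity depends on two auxiliaries acting in a loosely organised transition state, so the meso and mismatched isomers are expected alongside A9.
  - The electron-rich veratryl rings are themselves substrates for one-electron oxidants and hypervalent iodine reagents.
  - Two equivalents of auxiliary are consumed for one molecule of product.
- Comparison: on step count this road is clearly better. The chosen plan sets against it polar, two-electron bond formations of predictable selectivity, copper used catalytically, an absolute configuration that needs no auxiliary, and a stepwise assembly that would also deliver analogues with two different aryl groups.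

Key step: step 3

Remark on the chemistry: the target SMILES corresponds to the (3R,4R) enantiomer. The CIP order at the ring methines (CH2–O arm > neighbouring ring carbon > CH2–aryl arm) is the same in 11, 14, 15 and 17, so the descriptor R is carried through unchanged.

## Route

Step 1
Reactants: 1 dimethyl malonate; 2 (R)-epichlorohydrin
Product: 6 methyl (1S,5R)-2-oxo-3-oxabicyclo[3.1.0]hexane-1-carboxylate, via chlorohydrin alkoxide 3 (not isolated), via epoxy malonate 4 (not isolated), via hydroxymethyl cyclopropane diester 5 (not isolated)
Conditions: NaOMe (1.1 equiv), MeOH, 0 °C → reflux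
Reagents that add atoms: none
Why: Tandem malonate alkylation, cyclopropanation and lactonisation: the sodium enolate of 1 opens the epoxide of 2 at its CH2 terminus, alkoxide 3 closes to epoxide 4 with loss of chloride, the malonate anion opens 4 at the methine by 3-exo-tet attack with inversion to give 5, and the alkoxide lactonises onto the cis ester; the stereocentre of 2 becomes C5 (R) of 6 and fixes C1 (S) because only a cis ring fusion is possible.

Step 2
Reactants: 7 4-bromo-1,2-dimethoxybenzene
Product: 8 3,4-dimethoxyphenylmagnesium bromide
Conditions: Mg turnings, I2 (cat.), THF, reflux → rt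
Reagents that add atoms: magnesium, [Mg]
Why: Grignard formation by insertion of magnesium into the aryl C–Br bond; the methoxy groups are inert and the reagent is used as a titrated THF solution.

Step 3
Reactants: 6 methyl (1S,5R)-2-oxo-3-oxabicyclo[3.1.0]hexane-1-carboxylate; 8 3,4-dimethoxyphenylmagnesium bromide
Product: 10 methyl (3S,4R)-4-[(3,4-dimethoxyphenyl)methyl]-2-oxooxolane-3-carboxylate, via bromomagnesium malonate-type enolate 9 (not isolated)
Conditions: 8 (1.5 equiv), CuI (10 mol %), THF, −30 → −10 °C; then 1 M HCl
Reagents that add atoms: none
Why: Transmetalation of 8 to CuI gives an aryl cuprate (monovalent copper) that attacks the cyclopropane CH2 (C6) of 6 in an SN2-like homoconjugate (homo-Michael) addition; the C1–C6 bond breaks, its electron pair is taken up by both carbonyls as enolate 9, and acidic work-up gives 10. The closest known reaction type is the copper-catalysed Grignard opening of 2-oxo-3-oxabicyclo[3.1.0]hexane-1-carboxylates and of cyclopropane-1,1-diesters at the cyclopropane CH2. No ring is closed; the three-membered ring is opened and the lactone is kept. No lasting stereocentre is created: C5 of 6 is not involved and becomes C4 (R) of 10, while C3 is set on protonation, should settle trans to the C4 arm by equilibration through the enol, and is erased in step 4. The step needs attack at C6 and not at the methine C5 or at a carbonyl. C6 is the unhindered primary carbon, and the C1–C6 bond is the cyclopropane bond that projects out of the lactone plane and can overlap with the π* orbital of the ring carbonyl, whereas C1–C5 lies in that plane. The soft cuprate prefers the strained carbon to the hard carbonyl carbons, and once 9 has formed both carbonyls are masked as an enolate against the excess reagent.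

Step 4
Reactants: 10 methyl (3S,4R)-4-[(3,4-dimethoxyphenyl)methyl]-2-oxooxolane-3-carboxylate
Product: 11 (4R)-4-[(3,4-dimethoxyphenyl)methyl]oxolan-2-one
Conditions: LiCl (2 equiv), H2O (2 equiv), DMSO, 140 °C
Reagents that add atoms: none
Why: Krapcho dealkoxycarbonylation: chloride demethylates the doubly activated ester, the resulting β-carbonyl carboxylate loses CO2 and the enolate is protonated by water; C4 is not acidic and keeps its R configuration, and the labile C3 centre disappears.

Step 5
Reactants: 11 (4R)-4-[(3,4-dimethoxyphenyl)methyl]oxolan-2-one; 12 3,4-dimethoxybenzyl bromide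
Product: 14 (3R,4R)-3,4-bis[(3,4-dimethoxyphenyl)methyl]oxolan-2-one, via lithium lactone enolate 13 (not isolated)
Conditions: LiN(SiMe3)2 (1.1 equiv), THF, −78 °C; then 12 (1.1 equiv), DMPU, −78 → −20 °C
Reagents that add atoms: none
Why: Diastereoselective alkylation of a β-substituted γ-butyrolactone enolate: the C4 arylmethyl arm shields one face of the planar enolate 13, the benzylic bromide enters anti to it, and the new C3 centre is set trans (R) by substrate control; trans is also the more stable arrangement.

Step 6
Reactants: 14 (3R,4R)-3,4-bis[(3,4-dimethoxyphenyl)methyl]oxolan-2-one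
Product: 15 (2R,3R)-2,3-bis[(3,4-dimethoxyphenyl)methyl]butane-1,4-diol
Conditions: LiAlH4 (1.5 equiv), THF, 0 °C → rt; then H2O, aq NaOH
Reagents that add atoms: none
Why: Hydride reduction of a lactone to the 1,4-diol; aryl methyl ethers are inert to LiAlH4, reduction is faster than enolisation, and any enolisation would only return the more stable trans isomer.

Step 7
Reactants: 15 (2R,3R)-2,3-bis[(3,4-dimethoxyphenyl)methyl]butane-1,4-diol
Product: 17 (3R,4R)-3,4-bis[(3,4-dimethoxyphenyl)methyl]oxolane, via monotosylate 16 (not isolated)
Conditions: TsCl (1.1 equiv), pyridine, 0 °C → rt, then 50 °C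
Reagents that add atoms: none
Why: Mono-sulfonylation followed by intramolecular Williamson etherification (5-exo-tet) of 16 by the remaining hydroxyl; bonds are made and broken only at CH2 carbons, so both stereocentres are untouched, and the C2 symmetry of 15 makes the two hydroxyls equivalent.

## Compound list

1 | dimethyl malonate | COC(=O)CC(=O)OC | starting material
2 | (R)-epichlorohydrin, (2R)-2-(chloromethyl)oxirane | ClC[C@H]1CO1 | starting material
3 | dimethyl 2-[(2R)-3-chloro-2-hydroxypropyl]propanedioate (present as its sodium alkoxide) | COC(=O)C(C[C@@H](O)CCl)C(=O)OC | intermediate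
4 | dimethyl 2-{[(2R)-oxiran-2-yl]methyl}propanedioate | COC(=O)C(C[C@@H]1CO1)C(=O)OC | intermediate
5 | dimethyl (2R)-2-(hydroxymethyl)cyclopropane-1,1-dicarboxylate (present as its sodium alkoxide) | OC[C@@H]1CC1(C(=O)OC)C(=O)OC | intermediate
6 | methyl (1S,5R)-2-oxo-3-oxabicyclo[3.1.0]hexane-1-carboxylate | O=C1OC[C@@H]2C[C@]12C(=O)OC | intermediate
7 | 4-bromo-1,2-dimethoxybenzene | COc1ccc(Br)cc1OC | starting material
8 | 3,4-dimethoxyphenylmagnesium bromide | COc1ccc([Mg]Br)cc1OC | intermediate
9 | bromomagnesium enolate of 10, bromo{[(4R)-4-[(3,4-dimethoxyphenyl)methyl]-3-(methoxycarbonyl)-4,5-dihydrofuran-2-yl]oxy}magnesium | COC(=O)C1=C(O[Mg]Br)OC[C@@H]1Cc1ccc(OC)c(OC)c1 | intermediate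
10 | methyl (3S,4R)-4-[(3,4-dimethoxyphenyl)methyl]-2-oxooxolane-3-carboxylate (trans) | COC(=O)[C@H]1C(=O)OC[C@@H]1Cc1ccc(OC)c(OC)c1 | intermediate
11 | (4R)-4-[(3,4-dimethoxyphenyl)methyl]oxolan-2-one | O=C1C[C@@H](Cc2ccc(OC)c(OC)c2)CO1 | intermediate
12 | 3,4-dimethoxybenzyl bromide | COc1ccc(CBr)cc1OC | starting material
13 | lithium enolate of 11, lithium (4R)-4-[(3,4-dimethoxyphenyl)methyl]-4,5-dihydrofuran-2-olate | [Li]OC1=C[C@@H](Cc2ccc(OC)c(OC)c2)CO1 | intermediate
14 | (3R,4R)-3,4-bis[(3,4-dimethoxyphenyl)methyl]oxolan-2-one (trans) | COc1ccc(C[C@H]2C(=O)OC[C@@H]2Cc2ccc(OC)c(OC)c2)cc1OC | intermediate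
15 | (2R,3R)-2,3-bis[(3,4-dimethoxyphenyl)methyl]butane-1,4-diol | COc1ccc(C[C@@H](CO)[C@H](CO)Cc2ccc(OC)c(OC)c2)cc1OC | intermediate
16 | (2R,3R)-2,3-bis[(3,4-dimethoxyphenyl)methyl]-4-hydroxybutyl 4-methylbenzenesulfonate | COc1ccc(C[C@@H](CO)[C@H](COS(=O)(=O)c2ccc(C)cc2)Cc2ccc(OC)c(OC)c2)cc1OC | intermediate
17 | (3R,4R)-3,4-bis[(3,4-dimethoxyphenyl)methyl]oxolane, trans-3,4-bis(3,4-dimethoxybenzyl)tetrahydrofuran | COc1ccc(C[C@H]2COC[C@@H]2Cc2ccc(OC)c(OC)c2)cc1OC | target

## Step count and risk

Total step count: 7 (6 if reagent 8 is bought as its THF solution).
Longest linear sequence: 6 steps (steps 1, 3, 4, 5, 6, 7) from 1 and 2.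

**Step 3 (key step).** The most likely failure is slow transfer of the aryl group from copper to the cyclopropane CH2. Aryl cuprates are weaker nucleophiles in SN2-type openings than alkyl cuprates, so uncatalysed addition of 8 to the ester or lactone carbonyl of 6 could compete, and oxidative biaryl coupling could use up the reagent.

The fallback sets out from 12 and comes back to the route at 11. The imide tert-butyl 4-[(4R)-4-benzyl-2-oxo-1,3-oxazolidin-3-yl]-4-oxobutanoate F1 would be made by N-acylation of the lithiated (R)-4-benzyl oxazolidinone auxiliary with the pivaloyl mixed anhydride of mono-tert-butyl succinate. Deprotonation with NaN(SiMe3)2 in THF at −78 °C and Evans alkylation with 12 should give tert-butyl (3R)-4-[(4R)-4-benzyl-2-oxo-1,3-oxazolidin-3-yl]-3-[(3,4-dimethoxyphenyl)methyl]-4-oxobutanoate F2, the benzylic bromide entering opposite the auxiliary benzyl group. LiBH4 would remove the auxiliary reductively to give tert-butyl (3R)-3-[(3,4-dimethoxyphenyl)methyl]-4-hydroxybutanoate F3. CF3CO2H in CH2Cl2 would then close the lactone with loss of the tert-butyl group to give 11, and steps 5 to 7 follow unchanged.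

**Step 1.** The likely problem is erosion of enantiomeric purity. Direct displacement of chloride by the malonate anion competes with epoxide opening and leads into the enantiomeric series. Alkoxide-induced oligomerisation of the epoxide would lower the throughput.

The fallback sets out from 1 and comes back at 4, which continues to 6 in the same way. The sodium salt of 1 (NaH, THF, 0 °C) would be alkylated with (S)-glycidyl trifluoromethanesulfonate F4, prepared from the corresponding glycidol and Tf2O. A triflate is displaced far faster than the epoxide is opened, so 4 should form with the stereocentre untouched, and NaOMe in MeOH would then take 4 through 5 to 6.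

**Step 5.** Facial selectivity may be incomplete. Proton exchange between enolate 13 and product 14 could also lead to a second alkylation at C3 or to recovered 11.

The fallback sets out from 11 and comes back at 14. Enolate 13 would be added at −78 °C to 3,4-dimethoxybenzaldehyde, an aldol addition that cannot run on to a second substitution and should again take place anti to the C4 arm. The product is (3S,4R)-3-[(3,4-dimethoxyphenyl)(hydroxy)methyl]-4-[(3,4-dimethoxyphenyl)methyl]oxolan-2-one F5 as a mixture of carbinol epimers. Hydrogenolysis of the electron-rich benzylic C–OH bond (H2, Pd/C, AcOH, catalytic HClO4) would remove the carbinol centre and give 14.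

**Step 7.** A second sulfonylation of 16 may outrun ring closure, and chloride may displace the tosylate. Both divert material to open-chain bis-electrophiles.

The fallback sets out from 14 and comes back at 17, bypassing 15 and 16. Partial reduction with i-Bu2AlH in CH2Cl2 at −78 °C would give the lactol (3R,4R)-3,4-bis[(3,4-dimethoxyphenyl)methyl]oxolan-2-ol F6 as a mixture of anomers. Ionic hydrogenation of the derived oxocarbenium ion with Et3SiH and BF3·OEt2 in CH2Cl2 at −78 °C would give 17. Excess silane and low temperature are needed so that hydride capture outruns attack of a veratryl ring on the cation.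

## Further compounds

F1 | step 3 | tert-butyl 4-[(4R)-4-benzyl-2-oxo-1,3-oxazolidin-3-yl]-4-oxobutanoate | CC(C)(C)OC(=O)CCC(=O)N1[C@H](Cc2ccccc2)COC1=O
F2 | step 3 | tert-butyl (3R)-4-[(4R)-4-benzyl-2-oxo-1,3-oxazolidin-3-yl]-3-[(3,4-dimethoxyphenyl)methyl]-4-oxobutanoate | CC(C)(C)OC(=O)C[C@@H](Cc1ccc(OC)c(OC)c1)C(=O)N1[C@H](Cc2ccccc2)COC1=O
F3 | step 3 | tert-butyl (3R)-3-[(3,4-dimethoxyphenyl)methyl]-4-hydroxybutanoate | CC(C)(C)OC(=O)C[C@@H](Cc1ccc(OC)c(OC)c1)CO
F4 | step 1 | (S)-glycidyl trifluoromethanesulfonate, [(2S)-oxiran-2-yl]methyl trifluoromethanesulfonate | O=S(=O)(OC[C@@H]1CO1)C(F)(F)F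
F5 | step 5 | (3S,4R)-3-[(3,4-dimethoxyphenyl)(hydroxy)methyl]-4-[(3,4-dimethoxyphenyl)methyl]oxolan-2-one (carbinol epimers) | COc1ccc(C(O)[C@H]2C(=O)OC[C@@H]2Cc2ccc(OC)c(OC)c2)cc1OC
F6 | step 7 | (3R,4R)-3,4-bis[(3,4-dimethoxyphenyl)methyl]oxolan-2-ol (anomers) | COc1ccc(C[C@H]2C(O)OC[C@@H]2Cc2ccc(OC)c(OC)c2)cc1OC
A1 | alternative 1 | di-(−)-menthyl succinate | CC(C)[C@@H]1CC[C@@H](C)C[C@H]1OC(=O)CCC(=O)O[C@@H]1C[C@H](C)CC[C@H]1C(C)C
A2 | alternative 1 | bis(chloromethyl) ether | ClCOCCl
A3 | alternative 1 | di-(−)-menthyl (3R,4R)-tetrahydrofuran-3,4-dicarboxylate | CC(C)[C@@H]1CC[C@@H](C)C[C@H]1OC(=O)[C@H]1COC[C@@H]1C(=O)O[C@@H]1C[C@H](C)CC[C@H]1C(C)C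
A4 | alternative 2 | (2R,3R)-2,3-dimethylbutanedioic acid | C[C@@H](C(=O)O)[C@@H](C)C(=O)O
A5 | alternative 2 | (2R,3R)-2,3-dimethyl-N1,N4-di(quinolin-8-yl)butanediamide | C[C@@H](C(=O)Nc1cccc2cccnc12)[C@@H](C)C(=O)Nc1cccc2cccnc12
A6 | alternative 2 | 4-iodo-1,2-dimethoxybenzene | COc1ccc(I)cc1OC
A7 | alternative 2 | (2R,3R)-2,3-bis(3,4-dimethoxybenzyl)-N1,N4-di(quinolin-8-yl)succinamide | COc1ccc(C[C@@H](C(=O)Nc2cccc3cccnc23)[C@H](C(=O)Nc2cccc3cccnc23)Cc2ccc(OC)c(OC)c2)cc1OC
A8 | alternative 3 | (4S)-4-benzyl-3-[3-(3,4-dimethoxyphenyl)propanoyl]-1,3-oxazolidin-2-one | COc1ccc(CCC(=O)N2[C@@H](Cc3ccccc3)COC2=O)cc1OC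
A9 | alternative 3 | (2R,3R)-2,3-bis(3,4-dimethoxybenzyl)succinyl bis[(S)-4-benzyloxazolidin-2-one] | COc1ccc(C[C@@H](C(=O)N2[C@@H](Cc3ccccc3)COC2=O)[C@H](C(=O)N2[C@@H](Cc3ccccc3)COC2=O)Cc2ccc(OC)c(OC)c2)cc1OC
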